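(The numbers in the tables come from a simulation on assumed constants.)

- The cedar run's target fell at 0.168 min⁻¹ on a logarithmic scale early and at 0.104 min⁻¹ late, whereas the reciprocal of its target fraction rose nearly steadily, by 0.524 min⁻¹.

| flask | substrate | remark | time |
|---|---|---|---|
| elm | 0.40 M | the very flask that is asked about, followed so far |  |
| cedar | 0.27 M | run made earlier |  |
| flask | 0.40 M |  | 12 min |

elm run (percent of the substrate charged)

| time / s | target / % |
|---|---|
| 10.0 | 27.3 |
| 30.0 | 37.2 |
| 60.0 | 33.7 |
| 80.0 | 31.5 |

cedar run (percent of the substrate charged)

| time / min | target / % |
|---|---|
| 1.00 | 39.3 |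
| 3.00 | 28.1 |
| 5.00 | 22.0 |
| 8.00 | 16.1 |

(scatter of a reading: 0.5 percentage points)

* the moment within 12 min at which there is most target
* the amount of target, in percent of the substrate charged, at that time

- I took this for a second-order loss, which in fractions scales with the charge, so for the elm flask I reckoned 0.776 min⁻¹: these are loss turnovers per minute, the steady rise of the reciprocal of the target fraction. The elm tail, with its scatter, read 0.622 min⁻¹.
- In my first extreme, the elm flask makes its target at once and then only loses it. Counting turnovers back from the 80.0 s reading gave a start of 46.7%.
- In my second extreme, the elm flask loses nothing and climbs towards that same fraction. The 10.0 s reading gave a climb of 5.27 min⁻¹, faster than the turnovers.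
- I placed the real elm flask between them, so I expected its peak after the start and below that fraction. Multiplying the climb by the fall, and setting the two rates equal with the target at the 37.2% read near the top, I got 0.551 min and 36.8%, lower than that starting fraction.
- The forecast, where “Formation then balances loss”, gave 0.47 min and 37.6%, earlier and higher than my reckoning.
- The elm flask gave 36.3% at 0.519 min, when 44.7% of the charge stood as self-condensation product. For 12 min I reckoned 9.31 turnovers, which gave me 8.73% of target, and the elm flask held 8.63%.

    substrate ⇌ target (K = 1.90, k = 0.0520 s⁻¹)
    2 substrate → self-condensation product (k = 0.100 M⁻¹ s⁻¹)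

- For a neighbouring flask with 0.68 M of substrate, I scaled the turnovers to 15.8 in 12 min. Assuming the starting fraction of the elm flask, that gave me 5.56% of target, and the computed neighbour ended at 5.49%.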